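## Analysis of the target

Atom labels: the non-hydrogen atoms of target 29 are numbered C1 to O27 in the order of its SMILES string, and each label is kept for the same atom in every intermediate.

- The target is a bicyclo[3.2.1]octane-2,4,8-trione with bridgeheads C10 and C23. Ring A (C7, C8, C10, C26, C23, C24) holds the enolised 1,3-dione and the C7 acyl group. Ring B (C10, C12, C13, C23, C26) contains the one-carbon ketone bridge C26. Ring C (C13, C14, C17, C22, C23) is a cyclopentane fused to the two-carbon bridge.
- There are five stereocentres, (3R,10S,13S,17S,23S). C10 and C23 are quaternary bridgeheads locked to each other. C13 places ring C on the side of the C26 bridge. C17 carries the 2-hydroxypropan-2-yl group cis to C26. C3 is remote and must be brought in enantiopure.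
- Sensitive groups: the non-enolisable β-dicarbonyl pairs around C26 (cleavage by nucleophiles), the acidic enolised triketone, the C3–H next to it, and the tertiary alcohol within reach of C26.
- The difficulty is two quaternary bridgeheads in a small, heavily oxygenated cage, and tying the ring C stereocentres to that cage.
- The feature used: the ring A carbonyl C8 is bonded directly to the methyl-bearing quaternary bridgehead C10. A ketone next to a quaternary carbon is what a 1,2-shift of C12 from an oxygenated C8 to a carbinol C10 leaves behind. The bicyclo[3.2.1]octane can therefore come from a bicyclo[2.2.2]octane, the natural product of a cyclohexadienone Diels–Alder reaction.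

## Retrosynthetic reasoning

**29 ⇒ 26 + 27.** The C5–C7 bond is cut last. The acyl group carries the only stereocentre that can epimerise through the triketone, so it should not meet acid, base or organometallics. The forward step must C-acylate the 1,3-dione of 26 with acid 27 without a ketene.

**26 ⇒ 25 ⇒ 23.** The C26 ketone is unmasked from dioxolane 25 only after the two C18 methyl groups are in place. A methyl nucleophile then meets 23 with C8 and C24 tied up as a dione enolate and C26 still a ketal. The strained bridging ketone is never exposed to it.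

**23 ⇒ 22 (key disconnection).** The C10–C12 bond is cut and C12 is re-attached to C8, which carries a methoxy group; C10 becomes a tertiary carbinol. This turns the one-, two- and three-atom bridges of 23 into the three two-atom bridges of bicyclo[2.2.2]octane 22. The forward step needs the C10–O bond antiperiplanar to C8–C12, and an acid-stable ketal and ester.

**22 ⇒ 21 ⇒ 20.** C13–H and the C10 methyl are both added by external reagents whose face is dictated by the cage.
- C13 is not set in the cycloaddition. A tethered alkene would have to put C14 next to the dioxolane oxygen that hangs under C26, and should instead place ring C on the wrong bridge.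
- C13 is kept trigonal (C12=C13 in 21). Hydrogen then comes from the open C7–C24 side and pushes ring C toward C26.
- While C12=C13 is still present, a methyl nucleophile enters the C10 ketone of 20 from that flat bridge. This puts the hydroxyl on the C7–C24 side, anti to C8–C12.

**20 ⇒ 19 ⇒ 18 ⇒ 17.** The C8–C12 and C13–C23 bonds are cut in a Diels–Alder sense. Masked ortho-benzoquinone 18 carries the diene C8=C7–C24=C23 and the tethered alkyne. The C26 ketal is made at the arene stage from a 2-hydroxyethyl ether, because a ketone between two quaternary carbons could not be ketalised later. The tether also directs ketalisation to C26 and not to the para position C24.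

**17 ⇒ 15 ⇒ 13 ⇒ 12 ⇒ 10.** The alkyne carbon C12 is added to aldehyde 15, which comes from the vinyl group of 13. The C14–C17 bond, the quaternary C14 and the stereocentre C17 come from an enantioselective ester-enolate Claisen rearrangement of ester 10.

**10 ⇒ 6 ⇒ 5 ⇒ 3 ⇒ 1 (with 4, 7, 8).** Lactone 5 fixes the three-carbon chain at C23 and marks the C26 oxygen; it comes from catechol 3 and acid 4. Opening the lactone with alcohol 7 and alkylating with ether 8 gives 10. The C10 oxygen is put in place at the start by converting the formyl group of aldehyde 1 into a hydroxyl.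

## Alternatives that were turned down

**Alternative 1:** anodic dearomative (3+2) annulation.
- Disconnection: C13–C23 and C10–C12 are cut together, back to the aromatic acylphloroglucinol A1 with a ketene dithioacetal tether.
- Forward key step: two-electron anodic oxidation; C13 attacks C23, the sulfur-stabilised cation at C12 is caught by C10, and the bis(methylthio) trione A2 results.
- For it: two rings, both quaternary bridgeheads and the dearomatisation in one operation, with every carbon of the target already present. C26 is trigonal when the bonds form, so ring C can take its place beside C26 without a ketal in the way. On step economy and on this stereochemical point it is stronger than the chosen route.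
- Against it:
  - the hexasubstituted triphenol is at least as easily oxidised as the ketene dithioacetal;
  - the C12 cation can be trapped by a phenol oxygen (five-membered ether) instead of by the fully substituted C10;
  - C3 and the triketone must survive the electrolysis;
  - C12 must afterwards be desulfurised next to the bridging ketone.
- Comparison: the chosen route is longer, but each C–C bond is made by a reaction whose regiochemistry is fixed by a tether or by an antiperiplanar shift.

**Alternative 2:** formal [4+2] on a cyclopentenone ester, ring contraction later.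
- Disconnection: C13–C14 and C22–C23 of a six-membered ring, back to silyloxydiene A3 and cyclopentenone ester A4.
- Forward key step: a chiral copper–bis(oxazoline) Lewis acid joins the dimethyl terminus of A3 to C13 and its methylene terminus to C23, giving cis-hydrindane A5.
- For it: absolute configuration comes from a catalyst, and the cis ring fusion sets H13 and the C23 ester (the future C24) correctly in the bond-forming step. On both points it is stronger than the chosen route, which uses a stoichiometric chiral boron reagent and a face-selective hydrogenation.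
- Against it:
  - the diene terminus that must form quaternary C14 is fully substituted, so a stepwise and less selective pathway is likely;
  - the six-membered ring of A5 still contains C18, which must be pushed out by a ring contraction that also creates C17;
  - ring A, with quaternary C10 and C8, must then be built onto a crowded cyclopentanone by enolate chemistry.
- Comparison: more steps after the key step than the chosen route has in total after the cycloaddition, and the hardest centre (C10) is left to the end. In the chosen route C10 is made by the rearrangement itself.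

**Alternative 3:** diazo ester insertion into a fused cyclobutanone.
- Disconnection: C10 is removed from between C26 and C12, back to cyclobutanone A6 and diazo ester A7.
- Forward key step: Lewis acid-catalysed addition of A7 to the C26 carbonyl and migration of C12 with loss of nitrogen give cyclopentanone A8 with quaternary C10.
- For it: ring B and C10 form in one strain-driven catalytic step, and the methylene carbon is the expected migrating group. The vinyl group and the new ester are placed for a short closure of ring A. In making C10 in one step it matches the chosen route.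
- Against it:
  - the configuration of C10 (ester versus methyl relative to the C23 vinyl group) is decided at a planar diazo carbon with no strong control element, and only one epimer can close ring A;
  - the carbonyl of A6 is flanked by quaternary C23 and is hindered toward a substituted diazo ester;
  - A6 itself needs a stereocontrolled [2+2] route.
- Comparison: in the chosen route C10 is a bridgehead whose configuration is forced by the cage, and the starting materials are simple aromatics.

Key step: step 14

Remark 1: with Et3N in toluene/hexane the (R,R)-diazaborolidine bromide is assumed to give (S)-12 through the E(O)-boron enolate 11; if the sense is the opposite, the (S,S)-reagent is used and nothing else changes.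

Remark 2: 26 and 29 are drawn as open hydroxy ketones; ring–chain equilibration with the C18–O–C26 hemiketal does not change the chemistry.

## Route

Step 1
Reactants: 1 2-hydroxy-4,6-dimethoxybenzaldehyde
Product: 3 3,5-dimethoxybenzene-1,2-diol, via aryl formate 2 (not isolated)
Conditions: 30% aq. H2O2, NaOH, THF/H2O, 0 °C to rt, N2; then 1 M HCl
Reagents that add atoms: hydrogen peroxide, OO
Why: Dakin oxidation: hydroperoxide adds to the ortho-hydroxy aldehyde, the aryl group migrates to oxygen and formate 2 is saponified in the flask. This turns the formyl carbon into the C10 oxygen, ortho to the C26 oxygen.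

Step 2
Reactants: 3 3,5-dimethoxybenzene-1,2-diol; 4 acrylic acid
Product: 5 8-hydroxy-5,7-dimethoxychroman-2-one
Conditions: polystyrenesulfonic acid resin (Amberlyst 15), toluene, reflux, Dean–Stark trap
Reagents that add atoms: none
Why: Acid-catalysed hydroarylation–lactonisation (dihydrocoumarin synthesis from a phenol and acrylic acid). Only the C26 hydroxyl has a free ortho carbon (C23), so the lactone fixes the chain at C23 and distinguishes the C26 oxygen from the C10 hydroxyl.

Step 3
Reactants: 5 8-hydroxy-5,7-dimethoxychroman-2-one
Product: 6 8-(benzyloxy)-5,7-dimethoxychroman-2-one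
Conditions: BnBr, K2CO3, acetone, 50 °C
Reagents that add atoms: benzyl bromide, BrCc1ccccc1
Why: Williamson etherification of the only free phenol. A benzyl ether, unlike a silyl or acyl group, cannot migrate to the neighbouring phenoxide released in step 4.

Step 4
Reactants: 6 8-(benzyloxy)-5,7-dimethoxychroman-2-one; 7 3-methylbut-2-en-1-ol; 8 benzyl 2-bromoethyl ether
Product: 10 3-methylbut-2-en-1-yl 3-{3-(benzyloxy)-2-[2-(benzyloxy)ethoxy]-4,6-dimethoxyphenyl}propanoate, via ring-opened phenol ester 9 (not isolated)
Conditions: NaH, 7, THF, 0 °C; then 8, NaI (cat.), DMF, 50 °C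
Reagents that add atoms: none
Why: Transesterification of the aryl lactone by the sodium alkoxide of 7 frees the C26 phenoxide 9, which is O-alkylated in the same flask before it can re-close the lactone. This gives the Claisen ester and the masked 2-hydroxyethyl group on the C26 oxygen.

Step 5
Reactants: 10 3-methylbut-2-en-1-yl 3-{3-(benzyloxy)-2-[2-(benzyloxy)ethoxy]-4,6-dimethoxyphenyl}propanoate
Product: 12 (2S)-2-({3-(benzyloxy)-2-[2-(benzyloxy)ethoxy]-4,6-dimethoxyphenyl}methyl)-3,3-dimethylpent-4-enoic acid, via boron ketene acetal 11 (not isolated)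
Conditions: (4R,5R)-2-bromo-4,5-diphenyl-1,3-bis(p-tolylsulfonyl)-1,3,2-diazaborolidine, Et3N, toluene/hexane, −78 °C, then −20 °C to rt; aqueous work-up
Reagents that add atoms: none
Why: Enantioselective Ireland–Claisen rearrangement through a chiral boron ketene acetal. The chair [3,3] shift joins C17 to the dimethyl-substituted allyl terminus (quaternary C14), and the sulfonamide-substituted boron chooses the enolate face, which sets C17 as (S).

Step 6
Reactants: 12 (2S)-2-({3-(benzyloxy)-2-[2-(benzyloxy)ethoxy]-4,6-dimethoxyphenyl}methyl)-3,3-dimethylpent-4-enoic acid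
Product: 13 methyl (2S)-2-({3-(benzyloxy)-2-[2-(benzyloxy)ethoxy]-4,6-dimethoxyphenyl}methyl)-3,3-dimethylpent-4-enoate
Conditions: MeI, K2CO3, DMF, rt
Reagents that add atoms: iodomethane, CI
Why: SN2 O-alkylation of the carboxylate. Carbonate does not enolise the hindered ester, so C17 is untouched.

Step 7
Reactants: 13 methyl (2S)-2-({3-(benzyloxy)-2-[2-(benzyloxy)ethoxy]-4,6-dimethoxyphenyl}methyl)-3,3-dimethylpent-4-enoate
Product: 15 methyl (2S)-2-({3-(benzyloxy)-2-[2-(benzyloxy)ethoxy]-4,6-dimethoxyphenyl}methyl)-3,3-dimethyl-4-oxobutanoate, via vicinal diol 14 (not isolated)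
Conditions: OsO4 (2 mol %), NaIO4, 2,6-lutidine, dioxane/H2O, rt
Reagents that add atoms: sodium periodate (oxygen relayed through OsO4), [Na+].[O-]I(=O)(=O)=O
Why: Lemieux–Johnson cleavage (catalytic dihydroxylation, then periodate glycol cleavage) of the only alkene. It gives the non-enolisable aldehyde whose carbonyl carbon is C13.

Step 8
Reactants: 15 methyl (2S)-2-({3-(benzyloxy)-2-[2-(benzyloxy)ethoxy]-4,6-dimethoxyphenyl}methyl)-3,3-dimethyl-4-oxobutanoate
Product: 16 methyl (2S)-2-{[3-hydroxy-2-(2-hydroxyethoxy)-4,6-dimethoxyphenyl]methyl}-3,3-dimethyl-4-oxobutanoate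
Conditions: H2 (1 atm), 10% Pd/C, EtOAc, rt
Reagents that add atoms: none
Why: Hydrogenolysis of both benzyl ethers frees the C10 phenol and the primary alcohol. It is placed after the alkene is gone and before the alkyne exists, and a hindered aliphatic aldehyde is not reduced under these conditions.

Step 9
Reactants: 16 methyl (2S)-2-{[3-hydroxy-2-(2-hydroxyethoxy)-4,6-dimethoxyphenyl]methyl}-3,3-dimethyl-4-oxobutanoate
Product: 17 methyl (2S)-2-{[3-hydroxy-2-(2-hydroxyethoxy)-4,6-dimethoxyphenyl]methyl}-3,3-dimethylpent-4-ynoate
Conditions: dimethyl (1-diazo-2-oxopropyl)phosphonate, K2CO3, MeOH, 0 °C to rt, Ar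
Reagents that add atoms: dimethyl (1-diazo-2-oxopropyl)phosphonate, CC(=O)C(=[N+]=[N-])P(=O)(OC)OC
Why: Ohira–Bestmann (Seyferth–Gilbert) homologation: the diazomethylphosphonate anion made in the flask adds to the aldehyde, and loss of phosphate and nitrogen gives the terminal alkyne C12≡C13. The aldehyde has no α-hydrogen and carbonate in methanol does not touch C17.

Step 10
Reactants: 17 methyl (2S)-2-{[3-hydroxy-2-(2-hydroxyethoxy)-4,6-dimethoxyphenyl]methyl}-3,3-dimethylpent-4-ynoate
Product: 19 cycloadduct (1-methoxybicyclo[2.2.2]octa-5,7-dien-2-one: C10 ketone, C26 spiro-dioxolane, C7=C24 methoxy enol ether, C12=C13; ring C fused at C13–C23; C17 ester on the ring C face turned to the dioxolane bridge), via spiroketal dienone 18 (not isolated)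
Conditions: PhI(OAc)2, CH2Cl2, 0 °C; then toluene, 90 °C
Reagents that add atoms: none
Why: Oxidative dearomatisation of the phenol with intramolecular ketalisation gives masked ortho-benzoquinone 18, whose diene C8=C7–C24=C23 adds the tethered alkyne in an intramolecular Diels–Alder reaction (C8–C12 and C13–C23 bonds, ring C, quaternary C23). C17 chooses the diene face: in the five-membered transition ring it tilts away from the dioxolane oxygen under C26 and keeps its ester pseudo-equatorial, which places the ester on the ring C face turned to the dioxolane bridge. An alkyne is used because a vinyl group would fix C13 with ring C on the enol ether side; here C13 stays trigonal.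

Step 11
Reactants: 19 cycloadduct
Product: 20 diketone (as 19, but C24 ketone and C7H2 in place of the enol ether)
Conditions: 1 M aq. HCl, THF, 0 °C to rt
Reagents that add atoms: water, O
Why: Hydrolysis of the methyl enol ether (protonation at C7, hydration of the C24 oxocarbenium ion, loss of methanol) frees the C24 ketone and makes C7 tetrahedral. The dioxolane next to the C10 ketone ionises far more slowly and stays.

Step 12
Reactants: 20 diketone
Product: 21 unsaturated carbinol (C10 tertiary alcohol with OH on the C7–C24 side and CH3 on the C12 side; C12=C13, C24 ketone, C26 dioxolane, C17 ester)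
Conditions: MeMgBr (1.1 equiv), CH2Cl2/Et2O, −78 °C; aq. NH4Cl
Reagents that add atoms: methylmagnesium bromide, C[Mg]Br
Why: Grignard addition to the C10 ketone, which is activated by chelation to its α-oxygens and reacts before the C24 ketone and the ester. As with other bicyclo[2.2.2]oct-5-en-2-ones the reagent enters from the side of the flat C12=C13 bridge, away from the hydrogen on C7, so the methyl ends on the C12 side and the hydroxyl on the C7–C24 side (C10 set).

Step 13
Reactants: 21 unsaturated carbinol
Product: 22 1-methoxybicyclo[2.2.2]octan-2-ol (C8–OMe bridgehead, C10 carbinol with OH anti to C8–C12, C26 dioxolane, C24 ketone, ring C on the C26 side, C17 ester cis to C26)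
Conditions: H2 (3 atm), 10% Pd/C, EtOAc, rt
Reagents that add atoms: none
Why: Heterogeneous hydrogenation of the trisubstituted C12=C13 bond, which has no position to migrate to. The face toward the C10–C26 bridge is shielded by the C10 methyl and a dioxolane oxygen, so hydrogen arrives from the C7–C24 side and ring C swings toward C26 (C13 set).

Step 14
Reactants: 22 1-methoxybicyclo[2.2.2]octan-2-ol
Product: 23 bicyclo[3.2.1]octane-2,4-dione (C8 and C24 ketones, C7H2, C10 methyl-bearing bridgehead, C26 dioxolane, C17 ester)
Conditions: p-toluenesulfonic acid (anhydrous, 0.3 equiv), toluene, 80 °C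
Reagents that add atoms: none
Why: Protonation of the tertiary C10 hydroxyl and its loss as water go together with a 1,2-shift of C12 from C8 to C10, pushed by the lone pair of the bridgehead methoxy oxygen; the C8 methoxy-oxocarbenium ion takes up the water just released and loses methanol to give the C8 ketone. The closest known reaction type is the acid-mediated pinacol-type rearrangement of 1-methoxybicyclo[2.2.2]octan-2-ols from masked ortho-benzoquinone adducts to bicyclo[3.2.1]octan-2-ones. Ring B (C10, C12, C13, C23, C26) is closed by this suprafacial 1,2-alkyl migration, a contraction of one six-membered ring of the cage, not by an end-to-end cyclisation. The new quaternary stereocentre C10 is formed with inversion at the migration terminus, C12 entering anti to the departing oxygen, and as a bridgehead it is tied to C23. The selectivity needed is migration of C12 and not of C7 or of a ketal oxygen. It is secured by the C10–O bond lying antiperiplanar to C8–C12 (hydroxyl on the C7–C24 side, set in step 12), by C7 being α to the C24 carbonyl and so a poor migrating group, and by both dioxolane oxygens being eclipsed or gauche to the leaving group. Elimination toward the exocyclic C10 methylene is reversible under acid and feeds back into the rearrangement, the dioxolane re-closes if it opens, and the ester is inert.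

Step 15
Reactants: 23 bicyclo[3.2.1]octane-2,4-dione
Product: 25 tertiary alcohol (as 23, but C17 bears C(CH3)2OH), via methyl ketone 24 (not isolated)
Conditions: MeMgBr (6 equiv), anhydrous CeCl3, THF, −78 to 0 °C; aq. NH4Cl
Reagents that add atoms: methylmagnesium bromide, C[Mg]Br
Why: The first equivalent deprotonates C7, and the 1,3-dione enolate shields C8 and C24 while C26 is still a dioxolane. Double addition of the organocerium reagent to the ester gives the tertiary alcohol, with cerium trichloride suppressing enolisation of ketone 24 at C17.

Step 16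
Reactants: 25 tertiary alcohol
Product: 26 trione alcohol (C8, C24 and C26 ketones, C7H2, C17 C(CH3)2OH)
Conditions: 2 M aq. HCl, THF, 50 °C
Reagents that add atoms: water, O
Why: Acid hydrolysis of the dioxolane, helped by the neighbouring C18 hydroxyl which can take over the oxocarbenium ion, frees the C26 ketone. In water the tertiary alcohol re-forms if it ionises, and no stereolabile group is present yet.

Step 17
Reactants: 26 trione alcohol; 27 (R)-2-methylbutanoic acid
Product: 29 target (3R,10S,13S,17S,23S), via enol ester 28 (not isolated)
Conditions: DCC, DMAP, CH2Cl2, 0 °C to rt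
Reagents that add atoms: none
Why: Steglich O-acylation of the enolised 1,3-dione, then 4-(dimethylamino)pyridine-mediated O-to-C acyl migration, gives the 2-acyl-1,3-dione (C5–C7 bond), a standard way to acylate bicyclo[3.2.1]octane-2,4-diones. The ketene-free conditions keep C3 as (R), and the tertiary alcohol is not acylated.

## Compound list

1 | 2-hydroxy-4,6-dimethoxybenzaldehyde | COc1cc(O)c(C=O)c(OC)c1 | starting material
2 | 2-hydroxy-4,6-dimethoxyphenyl formate | COc1cc(O)c(OC=O)c(OC)c1 | intermediate
3 | 3,5-dimethoxybenzene-1,2-diol | COc1cc(O)c(O)c(OC)c1 | intermediate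
4 | acrylic acid | C=CC(=O)O | starting material
5 | 8-hydroxy-5,7-dimethoxychroman-2-one | O=C1CCc2c(OC)cc(OC)c(O)c2O1 | intermediate
6 | 8-(benzyloxy)-5,7-dimethoxychroman-2-one | O=C1CCc2c(OC)cc(OC)c(OCc3ccccc3)c2O1 | intermediate
7 | 3-methylbut-2-en-1-ol | CC(C)=CCO | starting material
8 | benzyl 2-bromoethyl ether | BrCCOCc1ccccc1 | starting material
9 | 3-methylbut-2-en-1-yl 3-[3-(benzyloxy)-2-hydroxy-4,6-dimethoxyphenyl]propanoate (formed as its sodium phenoxide) | CC(C)=CCOC(=O)CCc1c(OC)cc(OC)c(OCc2ccccc2)c1O | intermediate
10 | 3-methylbut-2-en-1-yl 3-{3-(benzyloxy)-2-[2-(benzyloxy)ethoxy]-4,6-dimethoxyphenyl}propanoate | CC(C)=CCOC(=O)CCc1c(OC)cc(OC)c(OCc2ccccc2)c1OCCOCc1ccccc1 | intermediate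
11 | E(O)-boron ketene acetal of 10 with the (4R,5R)-4,5-diphenyl-1,3-bis(p-tolylsulfonyl)-1,3,2-diazaborolidin-2-yl group on oxygen | CC(C)=CCO/C(OB1N(S(=O)(=O)c2ccc(C)cc2)[C@H](c2ccccc2)[C@@H](c2ccccc2)N1S(=O)(=O)c1ccc(C)cc1)=C\Cc1c(OC)cc(OC)c(OCc2ccccc2)c1OCCOCc1ccccc1 | intermediate
12 | (2S)-2-({3-(benzyloxy)-2-[2-(benzyloxy)ethoxy]-4,6-dimethoxyphenyl}methyl)-3,3-dimethylpent-4-enoic acid | C=CC(C)(C)[C@@H](C(=O)O)Cc1c(OC)cc(OC)c(OCc2ccccc2)c1OCCOCc1ccccc1 | intermediate
13 | methyl (2S)-2-({3-(benzyloxy)-2-[2-(benzyloxy)ethoxy]-4,6-dimethoxyphenyl}methyl)-3,3-dimethylpent-4-enoate | C=CC(C)(C)[C@@H](C(=O)OC)Cc1c(OC)cc(OC)c(OCc2ccccc2)c1OCCOCc1ccccc1 | intermediate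
14 | methyl (2S)-2-({3-(benzyloxy)-2-[2-(benzyloxy)ethoxy]-4,6-dimethoxyphenyl}methyl)-4,5-dihydroxy-3,3-dimethylpentanoate (both C4 epimers) | OCC(O)C(C)(C)[C@@H](C(=O)OC)Cc1c(OC)cc(OC)c(OCc2ccccc2)c1OCCOCc1ccccc1 | intermediate
15 | methyl (2S)-2-({3-(benzyloxy)-2-[2-(benzyloxy)ethoxy]-4,6-dimethoxyphenyl}methyl)-3,3-dimethyl-4-oxobutanoate | O=CC(C)(C)[C@@H](C(=O)OC)Cc1c(OC)cc(OC)c(OCc2ccccc2)c1OCCOCc1ccccc1 | intermediate
16 | methyl (2S)-2-{[3-hydroxy-2-(2-hydroxyethoxy)-4,6-dimethoxyphenyl]methyl}-3,3-dimethyl-4-oxobutanoate | O=CC(C)(C)[C@@H](C(=O)OC)Cc1c(OC)cc(OC)c(O)c1OCCO | intermediate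
17 | methyl (2S)-2-{[3-hydroxy-2-(2-hydroxyethoxy)-4,6-dimethoxyphenyl]methyl}-3,3-dimethylpent-4-ynoate | C#CC(C)(C)[C@@H](C(=O)OC)Cc1c(OC)cc(OC)c(O)c1OCCO | intermediate
18 | methyl (2S)-2-[(7,9-dimethoxy-6-oxo-1,4-dioxaspiro[4.5]deca-7,9-dien-10-yl)methyl]-3,3-dimethylpent-4-ynoate | C#CC(C)(C)[C@@H](C(=O)OC)CC1=C(OC)C=C(OC)C(=O)C12OCCO2 | intermediate
19 | cycloadduct: 1-methoxybicyclo[2.2.2]octa-5,7-dien-2-one with C10 ketone, C26 spiro-1,3-dioxolane, C7=C24 enol ether (OMe on C24), C12=C13, ring C fused at C13–C23, methyl ester on C17 on the ring C face turned to the dioxolane bridge | O=C1[C@@]2(OC)C=C3C(C)(C)[C@@H](C(=O)OC)C[C@@]3(C(OC)=C2)C14OCCO4 | intermediate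
20 | diketone: as 19 with C24 ketone and C7H2 | O=C1[C@@]2(OC)C=C3C(C)(C)[C@@H](C(=O)OC)C[C@@]3(C(=O)C2)C14OCCO4 | intermediate
21 | unsaturated carbinol: as 20 with C10 bearing CH3 (C12 side) and OH (C7–C24 side) | C[C@@]1(O)[C@@]2(OC)C=C3C(C)(C)[C@@H](C(=O)OC)C[C@@]3(C(=O)C2)C14OCCO4 | intermediate
22 | 1-methoxybicyclo[2.2.2]octan-2-ol: C8–OMe bridgehead, C10 carbinol (OH anti to C8–C12), C26 dioxolane, C24 ketone, ring C on the C26 side with H13 toward C24, C17 ester cis to C26 | C[C@@]1(O)[C@@]2(OC)C[C@H]3C(C)(C)[C@@H](C(=O)OC)C[C@@]3(C(=O)C2)C14OCCO4 | intermediate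
23 | bicyclo[3.2.1]octane-2,4-dione: C8 and C24 ketones, C7H2, C10 methyl bridgehead, C26 dioxolane, C17 methyl ester | C1C(=O)[C@]2(C)C[C@H]3C(C)(C)[C@@H](C(=O)OC)C[C@@]3(C1=O)C24OCCO4 | intermediate
24 | methyl ketone: as 23 with acetyl on C17 | C1C(=O)[C@]2(C)C[C@H]3C(C)(C)[C@@H](C(C)=O)C[C@@]3(C1=O)C24OCCO4 | intermediate
25 | tertiary alcohol: as 23 with 2-hydroxypropan-2-yl on C17 | C1C(=O)[C@]2(C)C[C@H]3C(C)(C)[C@@H](C(C)(C)O)C[C@@]3(C1=O)C24OCCO4 | intermediate
26 | trione alcohol: as 25 with C26 ketone | C1C(=O)[C@]2(C)C[C@H]3C(C)(C)[C@@H](C(C)(C)O)C[C@@]3(C1=O)C2=O | intermediate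
27 | (R)-2-methylbutanoic acid | CC[C@@H](C)C(=O)O | starting material
28 | enol ester: C8 enol (R)-2-methylbutanoate of 26 | C1=C(OC(=O)[C@H](C)CC)[C@]2(C)C[C@H]3C(C)(C)[C@@H](C(C)(C)O)C[C@@]3(C1=O)C2=O | intermediate
29 | target, (3R,10S,13S,17S,23S) in the atom labels used here | CC[C@@H](C)C(=O)C1=C(O)[C@]2(C)C[C@H]3C(C)(C)[C@@H](C(C)(C)O)C[C@@]3(C1=O)C2=O | target

## Step count and least certain steps

Total steps: 17. Longest linear sequence: 17 (from 1; compounds 4, 7, 8 and 27 are bought).

**Step 14 (key step).** The C10 carbinol is deactivated by two β-oxygens. Ionisation at the ketal carbon C26 may therefore compete, followed by an acyloin-type shift or loss of the ketal, which then blocks ionisation at C10; or the carbinol may simply not ionise.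
Fallback: from 22, activate the hydroxyl as a sulfonate with no free acid present. Tf2O and 2,6-di-tert-butyl-4-methylpyridine in CH2Cl2 at −78 °C should give the tertiary triflate of 22 F1, which ionises below 0 °C with the same antiperiplanar shift of C12. Aqueous work-up turns the C8 oxocarbenium ion into the ketone and the route is rejoined at 23.

**Step 10.** The unactivated alkyne may add slowly, so that long heating is needed. The bicyclo[2.2.2]octadienone can then lose its keto-ketal bridge by thermal cycloreversion with aromatisation. Facial control by C17 rests only on a small preference of the tether conformation and may be poor.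
Fallback: an alkyne equivalent that adds as an activated alkene. From 16, Horner–Wittig olefination with diethyl [(phenylsulfinyl)methyl]phosphonate and NaH gives methyl (2S,4E)-2-{[3-hydroxy-2-(2-hydroxyethoxy)-4,6-dimethoxyphenyl]methyl}-3,3-dimethyl-5-(phenylsulfinyl)pent-4-enoate F2. PhI(OAc)2 converts it into the sulfinyl-substituted spiroketal dienone F3, which cyclises at about 60 °C to the sulfinyl cycloadduct F4. Brief heating in toluene with CaCO3 causes syn-elimination of benzenesulfenic acid across C12–C13, and the route is rejoined at 19.

**Step 12.** Chemoselectivity between the C10 and C24 ketones may be incomplete, and any enolisation of C24 makes C7 trigonal and erodes the facial bias at C10.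
Fallback: from 19, add methanol across the enol ether (MeOH, pyridinium p-toluenesulfonate, rt) to give the C24 dimethyl ketal of 20 F5, in which C7 is tetrahedral and C10 is the only ketone. MeMgBr then gives the C24 dimethyl ketal of 21 F6. Dilute aqueous HCl in THF at 0 °C removes the dimethyl ketal but not the dioxolane, and the route is rejoined at 21.

**Step 13.** Facial selectivity of the hydrogenation may be poor, because the C7 hydrogen partly shields the intended face, or the hindered trisubstituted alkene may react slowly.
Fallback: change the order. From 21, run the acid rearrangement first; the migrating carbon is then trigonal and the product is the bicyclo[3.2.1]oct-6-ene-2,4-dione F7. Its exo face is closed by the dioxolane oxygen on the one-carbon bridge, so H2 over Pd/C should add from the side of the three-carbon bridge, and the route is rejoined at 23.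

**Step 5.** Enantiocontrol depends on clean enolate geometry, and the Lewis-acidic boron bromide could attack the benzyl or methyl ethers.
Fallback: substrate control by chirality transfer. From 6, open the lactone with the sodium alkoxide of (R)-4-methylpent-3-en-2-ol F8 and alkylate with 8 as in step 4 to give the (R)-4-methylpent-3-en-2-yl ester F9. LDA in THF at −78 °C, then Me3SiCl and warming, rearranges it through a chair transition state (carbinol methyl equatorial, E(O)-enolate) to (2S,4E)-2-({3-(benzyloxy)-2-[2-(benzyloxy)ethoxy]-4,6-dimethoxyphenyl}methyl)-3,3-dimethylhex-4-enoic acid F10. MeI and K2CO3 give its methyl ester F11. The conditions of step 7 cleave the propenyl group, and the route is rejoined at 15.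

## Further compounds

F1 | step 14 | tertiary triflate of 22 (C10–OSO2CF3) | C[C@@]1(OS(=O)(=O)C(F)(F)F)[C@@]2(OC)C[C@H]3C(C)(C)[C@@H](C(=O)OC)C[C@@]3(C(=O)C2)C14OCCO4
F2 | step 10 | methyl (2S,4E)-2-{[3-hydroxy-2-(2-hydroxyethoxy)-4,6-dimethoxyphenyl]methyl}-3,3-dimethyl-5-(phenylsulfinyl)pent-4-enoate (sulfur epimers) | O=S(c1ccccc1)/C=C/C(C)(C)[C@@H](C(=O)OC)Cc1c(OC)cc(OC)c(O)c1OCCO
F3 | step 10 | sulfinyl-substituted spiroketal dienone (as 18 with (E)-2-(phenylsulfinyl)vinyl in place of ethynyl) | O=S(c1ccccc1)/C=C/C(C)(C)[C@@H](C(=O)OC)CC1=C(OC)C=C(OC)C(=O)C12OCCO2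
F4 | step 10 | sulfinyl cycloadduct (as 19 with saturated C12–C13, phenylsulfinyl on C12; C12, C13 and sulfur epimers) | O=C1[C@@]2(OC)C(S(=O)c4ccccc4)C3C(C)(C)[C@@H](C(=O)OC)C[C@@]3(C(OC)=C2)C15OCCO5
F5 | step 12 | C24 dimethyl ketal of 20 | O=C1[C@@]2(OC)C=C3C(C)(C)[C@@H](C(=O)OC)C[C@@]3(C(OC)(OC)C2)C14OCCO4
F6 | step 12 | C24 dimethyl ketal of 21 | C[C@@]1(O)[C@@]2(OC)C=C3C(C)(C)[C@@H](C(=O)OC)C[C@@]3(C(OC)(OC)C2)C14OCCO4
F7 | step 13 | bicyclo[3.2.1]oct-6-ene-2,4-dione (as 23 with C12=C13) | C1C(=O)[C@]2(C)C=C3C(C)(C)[C@@H](C(=O)OC)C[C@@]3(C1=O)C24OCCO4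
F8 | step 5 | (R)-4-methylpent-3-en-2-ol | C[C@@H](O)C=C(C)C
F9 | step 5 | (2R)-4-methylpent-3-en-2-yl 3-{3-(benzyloxy)-2-[2-(benzyloxy)ethoxy]-4,6-dimethoxyphenyl}propanoate | CC(C)=C[C@@H](C)OC(=O)CCc1c(OC)cc(OC)c(OCc2ccccc2)c1OCCOCc1ccccc1
F10 | step 5 | (2S,4E)-2-({3-(benzyloxy)-2-[2-(benzyloxy)ethoxy]-4,6-dimethoxyphenyl}methyl)-3,3-dimethylhex-4-enoic acid | C/C=C/C(C)(C)[C@@H](C(=O)O)Cc1c(OC)cc(OC)c(OCc2ccccc2)c1OCCOCc1ccccc1
F11 | step 5 | methyl (2S,4E)-2-({3-(benzyloxy)-2-[2-(benzyloxy)ethoxy]-4,6-dimethoxyphenyl}methyl)-3,3-dimethylhex-4-enoate | C/C=C/C(C)(C)[C@@H](C(=O)OC)Cc1c(OC)cc(OC)c(OCc2ccccc2)c1OCCOCc1ccccc1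
A1 | alternative 1 | acylphloroglucinol with ketene dithioacetal tether and triethylsilyl-protected tertiary alcohol | CC[C@@H](C)C(=O)c1c(O)c(C)c(O)c(C[C@H](C(C)(C)O[Si](CC)(CC)CC)C(C)(C)C=C(SC)SC)c1O
A2 | alternative 1 | 12,12-bis(methylthio) derivative of the O-triethylsilyl target | CC[C@@H](C)C(=O)C1=C(O)[C@]2(C)C(SC)(SC)[C@H]3C(C)(C)[C@@H](C(C)(C)O[Si](CC)(CC)CC)C[C@@]3(C1=O)C2=O
A3 | alternative 2 | tert-butyl(dimethyl)[(4-methylpenta-1,3-dien-3-yl)oxy]silane | C=CC(O[Si](C)(C)C(C)(C)C)=C(C)C
A4 | alternative 2 | methyl 5-oxocyclopent-1-ene-1-carboxylate | COC(=O)C1=CCCC1=O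
A5 | alternative 2 | cis-hydrindane keto ester silyl enol ether | C1C[C@H]2C(C)(C)C(O[Si](C)(C)C(C)(C)C)=CC[C@@]2(C(=O)OC)C1=O
A6 | alternative 3 | ring C-fused bicyclo[3.2.0]heptan-6-one with vinyl at C23 and methyl ester at C17 | O=C1C[C@H]2C(C)(C)[C@@H](C(=O)OC)C[C@@]12C=C
A7 | alternative 3 | methyl 2-diazopropanoate | COC(=O)C(C)=[N+]=[N-]
A8 | alternative 3 | ring B/ring C keto diester with quaternary C10 and vinyl at C23 | COC(=O)[C@]1(C)C[C@H]2C(C)(C)[C@@H](C(=O)OC)C[C@@]2(C=C)C1=O
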